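## Retrosynthetic overview

1. Numbering: unit 1 is the 5,7-dihydroxyflavanone (rings A, C, B; O1 to C8a, C1' to C6'). Unit 2 is the 5''-hydroxy-7''-methoxyflavanone (rings D, F, E; double-primed atoms). The units are joined C3'-C8''.
2. The plan rests on ring D. Five of its six carbons are substituted, C8'' carries ring B, and its 1,3,5-oxygens are three different functions (phenol at C5'', methyl ether at C7'', pyranone oxygen at C8a''). C7''-C6''-C5''-C4a'' come from a 3-alkoxycyclobutenone and C8''-C8a'' from an aryl siloxyalkyne. Each oxygen therefore arrives in a different state, and the crowded C3'-C8'' bond starts life as an aryl-alkyne bond.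
3. Late disconnections: O1-C2 (ring C) and O1''-C2'' (ring F) by catalyst-controlled oxa-Michael closure of ester-activated chalcones. Each chalcone C=C comes from a Knoevenagel condensation, and C4a''-C4'' from ortho-formylation of the C8a'' phenol.
4. Key disconnection: ring D into 3-(benzyloxy)cyclobutenone and the ring B siloxyalkyne (C7''-C8'', C8a''-C4a'', ring closure at C6''-C7''). The alkyne comes from a ring B benzoate by ynolate homologation.
5. Ring order: A, B and E are bought. D is made first (step 5), then F (step 12), then C (step 16).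

Key step: step 5

Abbreviation: ArB = 2-(benzyloxy)-5-(5,5-dimethyl-1,3-dioxan-2-yl)phenyl, that is ring B bonded through C3', with C4'-OBn and the masked C1' aldehyde.

Assumption 1: the quinidine-derived thiourea is taken to give the 2S series. A model flavanone closure settles the sense, and if it is opposite the quinine-derived pseudoenantiomer replaces it in steps 12 and 16 with no other change.

Assumption 2: the C3'-C8'' axis has three small ortho substituents and no descriptor in the target, so it is treated as configurationally mobile and is not controlled.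

## Route

Step 1
Reactants: 1 methyl 5-formylsalicylate
Product: 2 methyl 2-(benzyloxy)-5-formylbenzoate
Conditions: BnBr, K2CO3, DMF, rt to 50 °C
Reagents that add atoms: benzyl bromide, BrCc1ccccc1
Why: Williamson ether synthesis on the acidic salicylate phenol; the aldehyde and the methyl ester are inert to K2CO3 in DMF.

Step 2
Reactants: 2 methyl 2-(benzyloxy)-5-formylbenzoate
Product: 3 methyl 2-(benzyloxy)-5-(5,5-dimethyl-1,3-dioxan-2-yl)benzoate
Conditions: 2,2-dimethylpropane-1,3-diol, TsOH·H2O (cat.), toluene, Dean-Stark, reflux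
Reagents that add atoms: 2,2-dimethylpropane-1,3-diol, OCC(C)(C)CO
Why: Acid-catalysed acetalisation with azeotropic removal of water; the six-membered acetal is preferred to a 1,3-dioxolane because a 2-aryl-1,3-dioxolane can lose ethylene by base-induced cycloreversion under the alkyllithium warm-up of step 3, and because it better survives the later aqueous work-ups.

Step 3
Reactants: 3 methyl 2-(benzyloxy)-5-(5,5-dimethyl-1,3-dioxan-2-yl)benzoate
Product: 6 triisopropyl[(ArB-ethynyl)oxy]silane, via lithium dibromoenolate 4 (not isolated), via lithium ynolate 5 (not isolated)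
Conditions: CH2Br2, lithium 2,2,6,6-tetramethylpiperidide (from the amine and n-BuLi), THF, -78 °C; LiN(SiMe3)2; n-BuLi (kept close to the amount needed), -78 to 20 °C; iPr3SiOSO2CF3 (excess), -78 to 0 °C; NaHCO3 work-up
Reagents that add atoms: dibromomethane, BrCBr; triisopropylsilyl trifluoromethanesulfonate, CC(C)[Si](OS(=O)(=O)C(F)(F)F)(C(C)C)C(C)C
Why: Kowalski ester homologation stopped at the ynolate stage: LiCHBr2 adds to the ester, the dibromoketone is enolised to 4, bromine-lithium exchange triggers 1,2-aryl migration to ynolate 5, and the bulky silyl triflate reacts at oxygen rather than carbon, as is known for triisopropylsilyl ynol ethers made from aromatic and aliphatic esters.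

Step 4
Reactants: 7 cyclobutane-1,3-dione
Product: 8 3-(benzyloxy)cyclobut-2-en-1-one
Conditions: benzyl 2,2,2-trichloroacetimidate, CH2Cl2, 0 °C to rt
Reagents that add atoms: benzyl 2,2,2-trichloroacetimidate, N=C(OCc1ccccc1)C(Cl)(Cl)Cl
Why: The enol of 7 is a strongly acidic vinylogous carboxylic acid that protonates the imidate itself and is benzylated at oxygen within the ion pair, the trichloroacetimidate O-benzylation known for carboxylic acids and alcohols, at a temperature too low for ring opening of 8.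

Step 5
Reactants: 6 triisopropyl[(ArB-ethynyl)oxy]silane; 8 3-(benzyloxy)cyclobut-2-en-1-one
Product: 13 2-ArB-5-(benzyloxy)-3-(triisopropylsiloxy)phenol (free C7'' OH; C8a'' silyl ether; C5'' benzyl ether), via vinylketene 9 (not isolated), via vinylcyclobutenone 10 (not isolated), via dienylketene 11 (not isolated), via cyclohexadienone 12 (not isolated)
Conditions: 6 (1.1 equiv), toluene, sealed tube, 80 °C then 110 °C
Reagents that add atoms: none
Why: Heat opens 8 by four-electron electrocyclic cleavage of its C1-C4 bond to vinylketene 9, whose carbonyl carbon is attacked by the aryl-bearing alkyne carbon of 6 in a [2+2] cycloaddition that forms C7''-C8'' and C8a''-C4a'' and gives 10. Reversible four-electron opening of 10 gives dienylketene 11, which closes ring D by six-electron electrocyclisation (C6''-C7'' bond, a pericyclic six-membered carbocyclisation) to dienone 12, and tautomerisation gives phenol 13. The closest known reaction type is the Danheiser benzannulation of cyclobutenones with trialkylsiloxyalkynes, here with the less usual oxygen substituent at C3 of the four-membered ring. No stereocentre remains, since C4 of 10 is lost on ring opening. What has to be controlled is the orientation of the alkyne in the [2+2] event: oxygen donation makes the aryl-substituted carbon of 6 the electron-rich terminus, it bonds to the electrophilic ketene carbon, and ring B is thereby set beside the nascent C7'' hydroxyl while the OSi(iPr)3 group lands beside the unsubstituted C4a''. The three ring D oxygens therefore emerge as free phenol, silyl ether and benzyl ether, each addressable on its own.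

Step 6
Reactants: 13 2-ArB-5-(benzyloxy)-3-(triisopropylsiloxy)phenol
Product: 14 [2-ArB-5-(benzyloxy)-3-methoxyphenoxy]triisopropylsilane
Conditions: MeI, K2CO3, acetone, reflux
Reagents that add atoms: iodomethane, CI
Why: Williamson methylation of the only free hydroxyl (C7''); the aryl triisopropylsilyl ether, the benzyl ethers and the acetal are stable to K2CO3 in acetone.

Step 7
Reactants: 14 [2-ArB-5-(benzyloxy)-3-methoxyphenoxy]triisopropylsilane
Product: 15 2-ArB-5-(benzyloxy)-3-methoxyphenol
Conditions: Bu4NF, THF, 0 °C; aq. NH4Cl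
Reagents that add atoms: none
Why: Fluoride-induced cleavage of the aryl silyl ether frees the C8a'' phenol alone, since every other oxygen is an alkyl ether or an acetal oxygen.

Step 8
Reactants: 15 2-ArB-5-(benzyloxy)-3-methoxyphenol
Product: 17 3-ArB-6-(benzyloxy)-2-hydroxy-4-methoxybenzaldehyde, via salicyl alcohol 16 (not isolated)
Conditions: MgCl2 (anhydrous), Et3N, (CH2O)n, MeCN, reflux; cold aq. citric acid work-up
Reagents that add atoms: formaldehyde (as paraformaldehyde), C=O
Why: Casnati-Skattebøl ortho-formylation: formaldehyde is delivered inside the magnesium phenoxide chelate, so only the free ortho position C4a'' reacts (C8'' is blocked and the para position C6'' is out of reach) to give 16, which a second formaldehyde oxidises by hydride transfer, and the basic medium spares the acetal.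

Step 9
Reactants: 17 3-ArB-6-(benzyloxy)-2-hydroxy-4-methoxybenzaldehyde
Product: 18 tert-butyl 3-[3-ArB-6-(benzyloxy)-2-hydroxy-4-methoxyphenyl]-3-hydroxypropanoate (racemic carbinol; used crude)
Conditions: t-BuOAc, LiN(iPr)2 (3.2 equiv each), THF, -78 °C; then 17; aq. NH4Cl
Reagents that add atoms: tert-butyl acetate, CC(=O)OC(C)(C)C
Why: Aldol addition of the lithium enolate of tert-butyl acetate, used in excess because the first equivalent deprotonates the phenol; the new carbinol centre is of no consequence since step 10 oxidises it.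

Step 10
Reactants: 18 tert-butyl 3-[3-ArB-6-(benzyloxy)-2-hydroxy-4-methoxyphenyl]-3-hydroxypropanoate
Product: 19 tert-butyl 3-[3-ArB-6-(benzyloxy)-2-hydroxy-4-methoxyphenyl]-3-oxopropanoate
Conditions: activated MnO2 (excess), CH2Cl2, rt
Reagents that add atoms: none
Why: MnO2 oxidises the electron-rich salicyl-type benzylic alcohol under neutral conditions to the hydrogen-bonded aryl ketone without touching the acetal or the benzyl ethers.

Step 11
Reactants: 19 tert-butyl 3-[3-ArB-6-(benzyloxy)-2-hydroxy-4-methoxyphenyl]-3-oxopropanoate; 20 4-(benzyloxy)benzaldehyde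
Product: 21 tert-butyl (E)-2-[3-ArB-6-(benzyloxy)-2-hydroxy-4-methoxybenzoyl]-3-[4-(benzyloxy)phenyl]prop-2-enoate
Conditions: piperidine (20 mol%), AcOH (20 mol%), 4 Å molecular sieves, toluene, rt
Reagents that add atoms: none
Why: Knoevenagel condensation of a β-keto ester with an aromatic aldehyde under piperidinium acetate catalysis; the ring B aldehyde is still masked so only 20 can condense, and the E isomer (ester trans to ring E) is expected on steric grounds.

Step 12
Reactants: 21 tert-butyl (E)-2-[3-ArB-6-(benzyloxy)-2-hydroxy-4-methoxybenzoyl]-3-[4-(benzyloxy)phenyl]prop-2-enoate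
Product: 24 4-(benzyloxy)-3-{(2S)-5-(benzyloxy)-2-[4-(benzyloxy)phenyl]-7-methoxy-4-oxochroman-8-yl}benzaldehyde, via ester flavanone 22 (not isolated), via acetal flavanone 23 (not isolated)
Conditions: N-[3,5-bis(trifluoromethyl)phenyl]-N'-[(9R)-6'-methoxycinchonan-9-yl]thiourea (10 mol%), toluene, -25 °C; then TsOH·H2O, 80 °C; then acetone/H2O, rt to 40 °C
Reagents that add atoms: water, O
Why: Enantioselective intramolecular oxa-Michael addition of a 2-hydroxyaryl alkylidene β-keto ester under bifunctional cinchona thiourea catalysis (the thiourea binds the dicarbonyl unit, the quinuclidine activates the C8a'' phenol) closes ring F and sets C2'' as S by catalyst control, after which acid removes the tert-butyl ester as isobutene and CO2 and wet acetone hydrolyses the acetal.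

Step 13
Reactants: 25 2',4',6'-trihydroxyacetophenone
Product: 26 1-[2,4-bis(benzyloxy)-6-hydroxyphenyl]ethan-1-one
Conditions: BnBr (2.1 equiv), K2CO3, DMF, rt to 50 °C
Reagents that add atoms: benzyl bromide, BrCc1ccccc1
Why: Williamson benzylation with two equivalents of halide stops at the diether because the last hydroxyl is deactivated by its hydrogen bond to the acetyl group.

Step 14
Reactants: 26 1-[2,4-bis(benzyloxy)-6-hydroxyphenyl]ethan-1-one
Product: 27 tert-butyl 3-[2,4-bis(benzyloxy)-6-hydroxyphenyl]-3-oxopropanoate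
Conditions: LiN(SiMe3)2 (3.3 equiv), THF, -78 °C; Boc2O, -78 to 0 °C; aq. NH4Cl
Reagents that add atoms: di-tert-butyl dicarbonate, CC(C)(C)OC(=O)OC(=O)OC(C)(C)C
Why: Claisen-type C-acylation of the phenoxide-enolate dianion; any aryl carbonate formed first is funnelled to the same product by Baker-Venkataraman-type O-to-C transfer, and the third equivalent of base stores 27 as its enolate.

Step 15
Reactants: 24 4-(benzyloxy)-3-{(2S)-5-(benzyloxy)-2-[4-(benzyloxy)phenyl]-7-methoxy-4-oxochroman-8-yl}benzaldehyde; 27 tert-butyl 3-[2,4-bis(benzyloxy)-6-hydroxyphenyl]-3-oxopropanoate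
Product: 28 tert-butyl (E)-2-[2,4-bis(benzyloxy)-6-hydroxybenzoyl]-3-(4-(benzyloxy)-3-{(2S)-5-(benzyloxy)-2-[4-(benzyloxy)phenyl]-7-methoxy-4-oxochroman-8-yl}phenyl)prop-2-enoate
Conditions: piperidine (10 mol%), AcOH (10 mol%), 4 Å molecular sieves, toluene, 0 °C to rt
Reagents that add atoms: none
Why: Knoevenagel condensation in which the β-keto ester of 27 is far more acidic than the C3'' methylene of the flavanone, so only 27 condenses with the aldehyde and the weakly basic buffer should leave C2'' untouched.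

Step 16
Reactants: 28 the ring A alkylidene β-keto ester of step 15
Product: 30 (2S,2''S)-penta-O-benzyl biflavanone (benzyl ethers at C5 C7 C4' C5'' C4'''; methyl ether at C7''), via ester biflavanone 29 (not isolated)
Conditions: N-[3,5-bis(trifluoromethyl)phenyl]-N'-[(9R)-6'-methoxycinchonan-9-yl]thiourea (10 mol%), toluene, -25 °C; then TsOH·H2O, 80 °C
Reagents that add atoms: none
Why: The same thiourea-catalysed enantioselective oxa-Michael closure, now of the ring A phenol onto the ring B alkylidene, closes ring C and sets C2 as S by catalyst control (the remote C2'' centre should have little say), and the acid neutralises the amine catalyst before heat removes the ester as isobutene and CO2.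

Step 17
Reactants: 30 (2S,2''S)-penta-O-benzyl biflavanone
Product: 31 CNP0237714.1, (2S,2''S)-5,7,4',5'',4'''-pentahydroxy-7''-methoxy-3',8''-biflavanone
Conditions: H2 (1 atm), Pd on carbon (10 wt% Pd), EtOAc/MeOH, rt
Reagents that add atoms: none
Why: Hydrogenolysis of five aryl benzyl ethers under neutral conditions, routine for benzylated flavanones; the methyl ether, both ketones and the cyclic benzylic C2-O1 bonds should survive one atmosphere of H2 at room temperature, and no base is present that could open the pyranone rings and racemise C2 or C2''.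

## Compound list

1 | methyl 5-formylsalicylate | COC(=O)c1cc(C=O)ccc1O | starting material
2 | methyl 2-(benzyloxy)-5-formylbenzoate | COC(=O)c1cc(C=O)ccc1OCc1ccccc1 | intermediate
3 | methyl 2-(benzyloxy)-5-(5,5-dimethyl-1,3-dioxan-2-yl)benzoate | COC(=O)c1cc(C2OCC(C)(C)CO2)ccc1OCc1ccccc1 | intermediate
4 | lithium 1-ArB-2,2-dibromoethen-1-olate (not isolated) | [Li+].[O-]C(=C(Br)Br)c1cc(C2OCC(C)(C)CO2)ccc1OCc1ccccc1 | intermediate
5 | lithium 2-ArB-ethyn-1-olate (not isolated) | [Li+].[O-]C#Cc1cc(C2OCC(C)(C)CO2)ccc1OCc1ccccc1 | intermediate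
6 | triisopropyl[(ArB-ethynyl)oxy]silane, ring B siloxyalkyne | CC(C)[Si](OC#Cc1cc(C2OCC(C)(C)CO2)ccc1OCc1ccccc1)(C(C)C)C(C)C | intermediate
7 | cyclobutane-1,3-dione | O=C1CC(=O)C1 | starting material
8 | 3-(benzyloxy)cyclobut-2-en-1-one | O=C1C=C(OCc2ccccc2)C1 | intermediate
9 | 3-(benzyloxy)buta-1,3-dien-1-one, vinylketene (not isolated) | C=C(OCc1ccccc1)C=C=O | intermediate
10 | 2-ArB-4-[1-(benzyloxy)ethenyl]-3-(triisopropylsiloxy)cyclobut-2-en-1-one, racemic (not isolated) | O=C1C(c2cc(C3OCC(C)(C)CO3)ccc2OCc2ccccc2)=C(O[Si](C(C)C)(C(C)C)C(C)C)C1C(=C)OCc1ccccc1 | intermediate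
11 | 2-ArB-5-(benzyloxy)-3-(triisopropylsiloxy)hexa-1,3,5-trien-1-one, ketene carbon and benzyloxyvinyl group cis on C3=C4 (not isolated) | O=C=C(c1cc(C2OCC(C)(C)CO2)ccc1OCc1ccccc1)/C(O[Si](C(C)C)(C(C)C)C(C)C)=C\C(=C)OCc1ccccc1 | intermediate
12 | 2-ArB-5-(benzyloxy)-3-(triisopropylsiloxy)cyclohexa-2,4-dien-1-one (not isolated) | O=C1CC(OCc2ccccc2)=CC(O[Si](C(C)C)(C(C)C)C(C)C)=C1c1cc(C2OCC(C)(C)CO2)ccc1OCc1ccccc1 | intermediate
13 | 2-ArB-5-(benzyloxy)-3-(triisopropylsiloxy)phenol | Oc1cc(OCc2ccccc2)cc(O[Si](C(C)C)(C(C)C)C(C)C)c1-c1cc(C2OCC(C)(C)CO2)ccc1OCc1ccccc1 | intermediate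
14 | [2-ArB-5-(benzyloxy)-3-methoxyphenoxy]triisopropylsilane | COc1cc(OCc2ccccc2)cc(O[Si](C(C)C)(C(C)C)C(C)C)c1-c1cc(C2OCC(C)(C)CO2)ccc1OCc1ccccc1 | intermediate
15 | 2-ArB-5-(benzyloxy)-3-methoxyphenol | COc1cc(OCc2ccccc2)cc(O)c1-c1cc(C2OCC(C)(C)CO2)ccc1OCc1ccccc1 | intermediate
16 | 2-ArB-5-(benzyloxy)-6-(hydroxymethyl)-3-methoxyphenol, present as its magnesium salt (not isolated) | COc1cc(OCc2ccccc2)c(CO)c(O)c1-c1cc(C2OCC(C)(C)CO2)ccc1OCc1ccccc1 | intermediate
17 | 3-ArB-6-(benzyloxy)-2-hydroxy-4-methoxybenzaldehyde | COc1cc(OCc2ccccc2)c(C=O)c(O)c1-c1cc(C2OCC(C)(C)CO2)ccc1OCc1ccccc1 | intermediate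
18 | tert-butyl 3-[3-ArB-6-(benzyloxy)-2-hydroxy-4-methoxyphenyl]-3-hydroxypropanoate, racemic carbinol | COc1cc(OCc2ccccc2)c(C(O)CC(=O)OC(C)(C)C)c(O)c1-c1cc(C2OCC(C)(C)CO2)ccc1OCc1ccccc1 | intermediate
19 | tert-butyl 3-[3-ArB-6-(benzyloxy)-2-hydroxy-4-methoxyphenyl]-3-oxopropanoate | COc1cc(OCc2ccccc2)c(C(=O)CC(=O)OC(C)(C)C)c(O)c1-c1cc(C2OCC(C)(C)CO2)ccc1OCc1ccccc1 | intermediate
20 | 4-(benzyloxy)benzaldehyde | O=Cc1ccc(OCc2ccccc2)cc1 | starting material
21 | tert-butyl (E)-2-[3-ArB-6-(benzyloxy)-2-hydroxy-4-methoxybenzoyl]-3-[4-(benzyloxy)phenyl]prop-2-enoate | COc1cc(OCc2ccccc2)c(C(=O)/C(C(=O)OC(C)(C)C)=C\c2ccc(OCc3ccccc3)cc2)c(O)c1-c1cc(C2OCC(C)(C)CO2)ccc1OCc1ccccc1 | intermediate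
22 | tert-butyl (2S)-8-ArB-5-(benzyloxy)-2-[4-(benzyloxy)phenyl]-7-methoxy-4-oxochromane-3-carboxylate, C3 labile (not isolated) | COc1cc(OCc2ccccc2)c2c(c1-c1cc(C3OCC(C)(C)CO3)ccc1OCc1ccccc1)O[C@H](c1ccc(OCc3ccccc3)cc1)C(C(=O)OC(C)(C)C)C2=O | intermediate
23 | (2S)-8-ArB-5-(benzyloxy)-2-[4-(benzyloxy)phenyl]-7-methoxychroman-4-one (not isolated) | COc1cc(OCc2ccccc2)c2c(c1-c1cc(C3OCC(C)(C)CO3)ccc1OCc1ccccc1)O[C@H](c1ccc(OCc3ccccc3)cc1)CC2=O | intermediate
24 | 4-(benzyloxy)-3-{(2S)-5-(benzyloxy)-2-[4-(benzyloxy)phenyl]-7-methoxy-4-oxochroman-8-yl}benzaldehyde | COc1cc(OCc2ccccc2)c2c(c1-c1cc(C=O)ccc1OCc1ccccc1)O[C@H](c1ccc(OCc3ccccc3)cc1)CC2=O | intermediate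
25 | 2',4',6'-trihydroxyacetophenone | CC(=O)c1c(O)cc(O)cc1O | starting material
26 | 1-[2,4-bis(benzyloxy)-6-hydroxyphenyl]ethan-1-one | CC(=O)c1c(O)cc(OCc2ccccc2)cc1OCc1ccccc1 | intermediate
27 | tert-butyl 3-[2,4-bis(benzyloxy)-6-hydroxyphenyl]-3-oxopropanoate | CC(C)(C)OC(=O)CC(=O)c1c(O)cc(OCc2ccccc2)cc1OCc1ccccc1 | intermediate
28 | tert-butyl (E)-2-[2,4-bis(benzyloxy)-6-hydroxybenzoyl]-3-(ring B aryl of 24)prop-2-enoate, (2''S) | COc1cc(OCc2ccccc2)c2c(c1-c1cc(/C=C(/C(=O)OC(C)(C)C)C(=O)c3c(O)cc(OCc4ccccc4)cc3OCc3ccccc3)ccc1OCc1ccccc1)O[C@H](c1ccc(OCc3ccccc3)cc1)CC2=O | intermediate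
29 | (2S,2''S)-penta-O-benzyl biflavanone carrying CO2t-Bu at C3, C3 labile (not isolated) | COc1cc(OCc2ccccc2)c2c(c1-c1cc([C@@H]3C(C(=O)OC(C)(C)C)C(=O)c4c(OCc5ccccc5)cc(OCc5ccccc5)cc4O3)ccc1OCc1ccccc1)O[C@H](c1ccc(OCc3ccccc3)cc1)CC2=O | intermediate
30 | (2S,2''S)-5,7,4',5'',4'''-penta-O-benzyl-7''-O-methyl-3',8''-biflavanone | COc1cc(OCc2ccccc2)c2c(c1-c1cc([C@@H]3CC(=O)c4c(OCc5ccccc5)cc(OCc5ccccc5)cc4O3)ccc1OCc1ccccc1)O[C@H](c1ccc(OCc3ccccc3)cc1)CC2=O | intermediate
31 | CNP0237714.1, (2S,2''S)-5,7,4',5'',4'''-pentahydroxy-7''-methoxy-3',8''-biflavanone | COc1cc(O)c2c(c1-c1cc([C@@H]3CC(=O)c4c(O)cc(O)cc4O3)ccc1O)O[C@H](c1ccc(O)cc1)CC2=O | target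

## Step count and risks

Total step count: 17.
Longest linear sequence: 14 steps (1, 2, 3, 5, 6, 7, 8, 9, 10, 11, 12, 15, 16, 17).

### Risk 1, step 5 (key step)

Process at risk:
- The vinylogous ester resonance of 8 may slow its electrocyclic opening.
- Ketene oligomerisation or thermal decay of the siloxyalkyne could then outrun capture by the ortho-substituted aryl alkyne.

Fallback (sets out from 6, returns at 14): the roles of the two partners are exchanged.
- Siloxyalkyne 6 takes up ketene (CH2=C=O gas, CH2Cl2, 0 °C to rt) in the known [2+2] cycloaddition of silyl ynol ethers. This gives 2-ArB-3-(triisopropylsiloxy)cyclobut-2-en-1-one F1, whose aryl group conjugates with and so favours the derived vinylketene.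
- Heating with methoxyacetylene (toluene, sealed tube) in the alkoxyalkyne version of the benzannulation should give 4-ArB-3-methoxy-5-(triisopropylsiloxy)phenol F2. Here the C7'' methyl ether is already in place and C5'' is the only free hydroxyl.
- Benzylation (BnBr, K2CO3, acetone) leads to 14.

### Risk 2, step 3

Process at risk:
- Surplus alkyllithium during the warm-up needed for aryl migration may metalate the benzylic CH2 of the ether or ring B.
- Part of the silylation may take place on carbon.

Fallback (sets out from 3, returns at 6): the ynolate is made by oxidation of an acetylide instead of by rearrangement.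
- LiAlH4 (THF, 0 °C) reduces 3 to [2-(benzyloxy)-5-(5,5-dimethyl-1,3-dioxan-2-yl)phenyl]methanol F3.
- MnO2 gives 2-(benzyloxy)-5-(5,5-dimethyl-1,3-dioxan-2-yl)benzaldehyde F4.
- Ohira-Bestmann homologation (dimethyl (1-diazo-2-oxopropyl)phosphonate, K2CO3, MeOH) gives 2-[4-(benzyloxy)-3-ethynylphenyl]-5,5-dimethyl-1,3-dioxane F5.
- One equivalent of n-BuLi at -78 °C, then lithium tert-butyl peroxide (from t-BuOOH and LiN(SiMe3)2), -78 to 0 °C, converts the acetylide into ynolate 5.
- iPr3SiOSO2CF3 traps 5 as 6.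

### Risk 3, step 12

Process at risk:
- Facial selectivity may be poor or closure slow, because the nucleophilic C8a'' phenol is flanked by ring B.
- Uncatalysed racemic closure could then compete.

Fallback (sets out from 17, returns at 23 and through the last stage of step 12 at 24): the C2'' centre is set by asymmetric conjugate arylation of a chromone instead of by C-O bond formation.
- HC≡CMgBr (excess, THF, 0 °C) adds to 17 to give 2-ArB-5-(benzyloxy)-6-(1-hydroxyprop-2-yn-1-yl)-3-methoxyphenol F6.
- MnO2 gives 1-[3-ArB-6-(benzyloxy)-2-hydroxy-4-methoxyphenyl]prop-2-yn-1-one F7.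
- Et2NH (cat., EtOH) closes the ynone through its enaminone to 8-ArB-5-(benzyloxy)-7-methoxy-4H-chromen-4-one F8.
- 4-(Benzyloxy)phenylboronic acid adds under Pd(OCOCF3)2 and 4-tert-butyl-2-(pyridin-2-yl)-4,5-dihydrooxazole (NH4PF6, H2O, ClCH2CH2Cl, 60 °C) to give 23. The ligand enantiomer is chosen on a model chromone for the 2S series.

## Further compounds

F1 | step 5 | 2-ArB-3-(triisopropylsiloxy)cyclobut-2-en-1-one | O=C1CC(O[Si](C(C)C)(C(C)C)C(C)C)=C1c1cc(C2OCC(C)(C)CO2)ccc1OCc1ccccc1
F2 | step 5 | 4-ArB-3-methoxy-5-(triisopropylsiloxy)phenol | COc1cc(O)cc(O[Si](C(C)C)(C(C)C)C(C)C)c1-c1cc(C2OCC(C)(C)CO2)ccc1OCc1ccccc1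
F3 | step 3 | [2-(benzyloxy)-5-(5,5-dimethyl-1,3-dioxan-2-yl)phenyl]methanol | OCc1cc(C2OCC(C)(C)CO2)ccc1OCc1ccccc1
F4 | step 3 | 2-(benzyloxy)-5-(5,5-dimethyl-1,3-dioxan-2-yl)benzaldehyde | O=Cc1cc(C2OCC(C)(C)CO2)ccc1OCc1ccccc1
F5 | step 3 | 2-[4-(benzyloxy)-3-ethynylphenyl]-5,5-dimethyl-1,3-dioxane | C#Cc1cc(C2OCC(C)(C)CO2)ccc1OCc1ccccc1
F6 | step 12 | 2-ArB-5-(benzyloxy)-6-(1-hydroxyprop-2-yn-1-yl)-3-methoxyphenol, racemic carbinol | COc1cc(OCc2ccccc2)c(C(O)C#C)c(O)c1-c1cc(C2OCC(C)(C)CO2)ccc1OCc1ccccc1
F7 | step 12 | 1-[3-ArB-6-(benzyloxy)-2-hydroxy-4-methoxyphenyl]prop-2-yn-1-one | COc1cc(OCc2ccccc2)c(C(=O)C#C)c(O)c1-c1cc(C2OCC(C)(C)CO2)ccc1OCc1ccccc1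
F8 | step 12 | 8-ArB-5-(benzyloxy)-7-methoxy-4H-chromen-4-one | COc1cc(OCc2ccccc2)c2c(c1-c1cc(C3OCC(C)(C)CO3)ccc1OCc1ccccc1)OC=CC2=O
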